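**Plan**

- Retrosynthesis: after removal of the helper groups (six O-benzyl, two benzyl ester, two C–Br), the dihydronaphthalene is cut at C2–C3 and at C8a–C1 into two identical rosmarinate units; these bonds are C8–C8′ and C6–C7′ of two caffeoyl C6–C3 chains. Each unit is then cut at its C7=C8 alkene (aldehyde + malonate) and at the malonyl–O bond to the lactate.
- Enabling feature: both halves are 4-hydroxycinnamoyl esters. The para OH (C7–OH on the naphthalene ring, 4′-OH on the pendant ring) lets one-electron oxidation place spin on C8, and the derived quinone methide is closed at C7′ by the ring carbon (C8a) para to the C6 oxygen.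
- Forward: (R)-danshensu → tribenzyl lactate → malonate half-ester; 3,4-dihydroxybenzaldehyde → 3-O-benzyl-5-bromo aldehyde; Knoevenagel–Doebner condensation joins them; FeCl3 dimerisation forms both C–C bonds and the carbocycle; debromination, then debenzylation.
- Helpers: bromine at C5 of the caffeoyl ring blocks 8–5′ and 8–O–4′ coupling (sinapate-like substitution), and benzyl groups leave one phenol per unit free; both are removed at the end.
- Stereochemistry: both lactate centres come from the chiral pool. C1/C2 arise trans in the ring closure; their absolute sense rests on weak induction by the lactates and is completed by separating the two diastereomeric trans dimers.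

Key step: step 6

Assumption: (R)-danshensu sodium salt and 3,4-dihydroxybenzaldehyde are taken as commercial materials; read from the SMILES, the target is (1R,2S) in the ring with (R) at both lactate carbons.

**Route**

Step 1
Reactants: 1 danshensu sodium salt
Product: 2 benzyl (2R)-3-[3,4-bis(benzyloxy)phenyl]-2-hydroxypropanoate
Conditions: BnBr (3.3 equiv), K2CO3 (2.2 equiv), DMF, Ar, rt → 50 °C
Reagents that add atoms: benzyl bromide BrCc1ccccc1
Why: Williamson O-alkylation in which carbonate ionises only the two phenols and the carboxylate is already an anion, so three benzyl groups go on in one operation while the secondary alcohol and the chiral-pool stereocentre stay untouched.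

Step 2
Reactants: 2 tribenzyl lactate; 3 Meldrum's acid
Product: 4 malonic acid half-ester of 2
Conditions: toluene, 105 °C
Reagents that add atoms: none
Why: Thermal ring-opening acylation of an alcohol by Meldrum's acid (loss of acetone) is the standard entry to malonic half-esters; it acylates oxygen without touching the C–O bond of the stereocentre, so (R) is retained.

Step 3
Reactants: 5 3,4-dihydroxybenzaldehyde
Product: 6 3-(benzyloxy)-4-hydroxybenzaldehyde
Conditions: NaH (2.2 equiv), DMSO, rt; BnBr (1.0 equiv), rt; aq. HCl work-up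
Reagents that add atoms: benzyl bromide BrCc1ccccc1
Why: Regioselective Williamson alkylation through the dianion, in which the 4-phenoxide is stabilised by the para formyl group, so the more basic 3-phenoxide takes the single equivalent of benzyl bromide.

Step 4
Reactants: 6 3-(benzyloxy)-4-hydroxybenzaldehyde
Product: 7 3-(benzyloxy)-5-bromo-4-hydroxybenzaldehyde
Conditions: Br2 (1.05 equiv), NaOAc, AcOH, rt
Reagents that add atoms: bromine BrBr
Why: Electrophilic aromatic bromination directed ortho to the free phenol (the vanillin → 5-bromovanillin pattern), C5 being the only open position ortho or para to OH; acetate buffers HBr so the benzyl ether survives.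

Step 5
Reactants: 4 malonic half-ester; 7 bromo aldehyde
Product: 8 bromine-blocked tetra-O-benzyl rosmarinate with free 4-OH
Conditions: pyridine, piperidine (0.1 equiv), 60 °C
Reagents that add atoms: none
Why: Knoevenagel–Doebner condensation of a malonic half-ester (condensation, then decarboxylative elimination) gives the (E)-cinnamate directly and tolerates the free phenol; the mild amine base should leave the α-acyloxy ester stereocentre intact.

Step 6
Reactants: 8 bromine-blocked rosmarinate (two molecules)
Product: 11 dibromo hexa-O-benzyl rabdosiin dibenzyl ester, via bis(quinone methide) 9 (not isolated), via mono(quinone methide) 10 (not isolated)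
Conditions: FeCl3·6H2O (1.1 equiv per 8), acetone–H2O (9:1), Ar, 20 °C
Reagents that add atoms: none
Why: Fe(III) oxidises the single free phenol of each molecule of 8 to a phenoxyl radical with spin density at C8, two radicals join C8–C8′ to bis(quinone methide) 9, one half re-aromatises by loss of H-8 to give 10, and its ring carbon C6 (para to the 3-benzyloxy group) then adds to C7′ of the remaining quinone methide, after which proton loss restores both arenes. The closest known reaction type is the FeCl3 dimerisation of sinapate esters to 1-aryl-1,2-dihydronaphthalene-2,3-dicarboxylates (thomasidioates) and the analogous biomimetic coupling of caffeate and rosmarinate esters. The only ring that closes, the cyclohexadiene ring C4a–C8a–C1–C2–C3–C4, forms by a 6-exo-trig Friedel–Crafts (vinylogous Michael) attack of the arene on the exocyclic quinone-methide carbon, the C8–C8′ bond before it being intermolecular. C2 is fixed in the radical–radical coupling, where the only stereo-differentiating elements are the (R)-lactate esters in a 1,4-relationship to C8, and C1 is set in the ring closure trans to the C2 ester (aryl and ester pseudo-axial, away from the C3 ester and the C8 bromine), as in the thomasidioate series. The step needs chemoselective oxidation (secured by benzylation of every other OH), C8–C8′ rather than C8–C5′ or C8–O–C4′ coupling (secured by bromine at C5, which mimics the 3,5-disubstitution of a sinapate), arylation at C6 rather than C2 (C6 is para to the benzyloxy group and unhindered) and bond formation on the Re face of the C8 that stays sp3. For this last selectivity the induction by the remote lactates should be modest, but because both lactates are (R) the (1R,2S) and (1S,2R) trans dimers are diastereomers, so 11 should be freed from its isomer by chromatography or crystallisation.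

Step 7
Reactants: 11 dibromo dimer
Product: 12 hexa-O-benzyl rabdosiin dibenzyl ester
Conditions: Bu3SnH (3 equiv), AIBN (0.2 equiv), toluene, 90 °C
Reagents that add atoms: none
Why: Radical-chain hydrodehalogenation in which the stannyl radical abstracts both aryl bromines and the aryl radicals are quenched by Sn–H faster than they can add or abstract intramolecularly (neither bromine is ortho to a benzyloxy group); benzyl ethers, esters, the trisubstituted enoate and all stereocentres should be untouched.

Step 8
Reactants: 12 hexa-O-benzyl rabdosiin dibenzyl ester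
Product: 13 rabdosiin
Conditions: BCl3 (1 M in CH2Cl2, 20 equiv), pentamethylbenzene (25 equiv), CH2Cl2, −78 → 0 °C; MeOH/H2O quench; reversed-phase purification under Ar
Reagents that add atoms: none
Why: Lewis-acid debenzylation with pentamethylbenzene as a non-basic benzyl-cation scavenger should remove six aryl benzyl ethers and two benzyl esters at low temperature without reducing the C3=C4 alkene (which hydrogenolysis would endanger) and without touching the secondary alkyl ester links or the four stereocentres.

**Compound list**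

1 | sodium (2R)-3-(3,4-dihydroxyphenyl)-2-hydroxypropanoate (danshensu sodium salt) | O[C@H](Cc1ccc(O)c(O)c1)C(=O)[O-].[Na+] | starting material
2 | benzyl (2R)-3-[3,4-bis(benzyloxy)phenyl]-2-hydroxypropanoate | O[C@H](Cc1ccc(OCc2ccccc2)c(OCc2ccccc2)c1)C(=O)OCc1ccccc1 | intermediate
3 | 2,2-dimethyl-1,3-dioxane-4,6-dione (Meldrum's acid) | CC1(C)OC(=O)CC(=O)O1 | starting material
4 | 3-{[(2R)-1-(benzyloxy)-3-[3,4-bis(benzyloxy)phenyl]-1-oxopropan-2-yl]oxy}-3-oxopropanoic acid | OC(=O)CC(=O)O[C@H](Cc1ccc(OCc2ccccc2)c(OCc2ccccc2)c1)C(=O)OCc1ccccc1 | intermediate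
5 | 3,4-dihydroxybenzaldehyde | O=Cc1ccc(O)c(O)c1 | starting material
6 | 3-(benzyloxy)-4-hydroxybenzaldehyde | O=Cc1ccc(O)c(OCc2ccccc2)c1 | intermediate
7 | 3-(benzyloxy)-5-bromo-4-hydroxybenzaldehyde | O=Cc1cc(Br)c(O)c(OCc2ccccc2)c1 | intermediate
8 | benzyl (2R)-3-[3,4-bis(benzyloxy)phenyl]-2-{[(2E)-3-[3-(benzyloxy)-5-bromo-4-hydroxyphenyl]prop-2-enoyl]oxy}propanoate | O=C(O[C@H](Cc1ccc(OCc2ccccc2)c(OCc2ccccc2)c1)C(=O)OCc1ccccc1)/C=C/c1cc(Br)c(O)c(OCc2ccccc2)c1 | intermediate
9 | bis[(2R)-1-(benzyloxy)-3-[3,4-bis(benzyloxy)phenyl]-1-oxopropan-2-yl] (2S,3S)-2,3-bis{[3-(benzyloxy)-5-bromo-4-oxocyclohexa-2,5-dien-1-ylidene]methyl}butanedioate (C8–C8′ bis(quinone methide); exocyclic C=C geometry not defined) | O=C(O[C@H](Cc1ccc(OCc2ccccc2)c(OCc2ccccc2)c1)C(=O)OCc1ccccc1)[C@@H](C=C1C=C(Br)C(=O)C(OCc2ccccc2)=C1)[C@H](C=C1C=C(Br)C(=O)C(OCc2ccccc2)=C1)C(=O)O[C@H](Cc1ccc(OCc2ccccc2)c(OCc2ccccc2)c1)C(=O)OCc1ccccc1 | intermediate (not isolated)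
10 | bis[(2R)-1-(benzyloxy)-3-[3,4-bis(benzyloxy)phenyl]-1-oxopropan-2-yl] (2E,3S)-2-[3-(benzyloxy)-5-bromo-4-hydroxybenzylidene]-3-{[3-(benzyloxy)-5-bromo-4-oxocyclohexa-2,5-dien-1-ylidene]methyl}butanedioate (mono(quinone methide); quinone-methide C=C geometry not defined) | O=C(O[C@H](Cc1ccc(OCc2ccccc2)c(OCc2ccccc2)c1)C(=O)OCc1ccccc1)/C(=C/c1cc(Br)c(O)c(OCc2ccccc2)c1)[C@H](C=C1C=C(Br)C(=O)C(OCc2ccccc2)=C1)C(=O)O[C@H](Cc1ccc(OCc2ccccc2)c(OCc2ccccc2)c1)C(=O)OCc1ccccc1 | intermediate (not isolated)
11 | bis[(2R)-1-(benzyloxy)-3-[3,4-bis(benzyloxy)phenyl]-1-oxopropan-2-yl] (1R,2S)-6-(benzyloxy)-1-[3-(benzyloxy)-5-bromo-4-hydroxyphenyl]-8-bromo-7-hydroxy-1,2-dihydronaphthalene-2,3-dicarboxylate | O=C(O[C@H](Cc1ccc(OCc2ccccc2)c(OCc2ccccc2)c1)C(=O)OCc1ccccc1)C1=Cc2cc(OCc3ccccc3)c(O)c(Br)c2[C@@H](c2cc(Br)c(O)c(OCc3ccccc3)c2)[C@@H]1C(=O)O[C@H](Cc1ccc(OCc2ccccc2)c(OCc2ccccc2)c1)C(=O)OCc1ccccc1 | intermediate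
12 | bis[(2R)-1-(benzyloxy)-3-[3,4-bis(benzyloxy)phenyl]-1-oxopropan-2-yl] (1R,2S)-6-(benzyloxy)-1-[3-(benzyloxy)-4-hydroxyphenyl]-7-hydroxy-1,2-dihydronaphthalene-2,3-dicarboxylate | O=C(O[C@H](Cc1ccc(OCc2ccccc2)c(OCc2ccccc2)c1)C(=O)OCc1ccccc1)C1=Cc2cc(OCc3ccccc3)c(O)cc2[C@@H](c2ccc(O)c(OCc3ccccc3)c2)[C@@H]1C(=O)O[C@H](Cc1ccc(OCc2ccccc2)c(OCc2ccccc2)c1)C(=O)OCc1ccccc1 | intermediate
13 | rabdosiin, (2R)-2-{[(1R,2S)-3-{[(1R)-1-carboxy-2-(3,4-dihydroxyphenyl)ethoxy]carbonyl}-1-(3,4-dihydroxyphenyl)-6,7-dihydroxy-1,2-dihydronaphthalene-2-carbonyl]oxy}-3-(3,4-dihydroxyphenyl)propanoic acid | O=C(O[C@H](Cc1ccc(O)c(O)c1)C(=O)O)C1=Cc2cc(O)c(O)cc2[C@@H](c2ccc(O)c(O)c2)[C@@H]1C(=O)O[C@H](Cc1ccc(O)c(O)c1)C(=O)O | target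

**Step count and risks**

Total steps: 8. Longest linear sequence: 6 (steps 1, 2, 5, 6, 7, 8; the aldehyde branch 3, 4, 5, 6, 7, 8 is equally long).

Steps most likely to fail:

1. Step 6. What may go wrong: little facial discrimination in the radical–radical coupling because the lactate centres are remote, possibly with the two diastereomeric dimers not separable; trapping of the quinone methide by water may also lower the mass balance. Fallback (ring built on an achiral ester, resolution of the small diacid, lactates attached afterwards), setting out from 7 and 2 and returning at 11. Wittig olefination of 7 with Ph3P=CHCO2tBu should give tert-butyl (2E)-3-[3-(benzyloxy)-5-bromo-4-hydroxyphenyl]prop-2-enoate F1. Its FeCl3 dimerisation under the conditions of step 6 should give the racemic trans di-tert-butyl dihydronaphthalene-2,3-dicarboxylate F2. TFA removes the tert-butyl groups, and crystallisation of a cinchona-alkaloid salt of the racemic acid should give the (1R,2S)-dihydronaphthalene-2,3-dicarboxylic acid F3. Alcohol 2 is converted with inversion (Appel reaction, CBr4/PPh3) into benzyl (2S)-3-[3,4-bis(benzyloxy)phenyl]-2-bromopropanoate F4. Double O-alkylation of the dicaesium salt of F3 (two equivalents of base, so that only the carboxylic acids are ionised) with F4 proceeds with a second inversion to (R) at both lactate carbons and gives 11.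

2. Step 8. What may go wrong: incomplete cleavage of the two benzyl esters under conditions mild enough for the aryl ethers, or damage to the oxidation-prone polyphenol on forcing. Fallback (carboxyl groups unmasked first by a different mechanism), setting out from 12 and returning at 13. Pd(OAc)2/Et3SiH/Et3N in CH2Cl2 should convert the two benzyl esters, without touching aryl benzyl ethers or the alkene, into the bis(triethylsilyl) ester F5. Aqueous methanolic work-up hydrolyses it to hexa-O-benzyl rabdosiin (free diacid) F6. BCl3/pentamethylbenzene at −78 °C then only has to cleave the six aryl benzyl ethers and gives 13.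

3. Step 7. What may go wrong: side reactions of the aryl radicals (attack on the pendant ring, hydrogen abstraction at C1 with loss of configuration) or stannyl-radical addition to the enoate. Fallback (no blocking group at all), setting out from 4 and 6 and returning at 12. Knoevenagel–Doebner condensation of 4 with 6 should give the bromine-free rosmarinate, benzyl (2R)-3-[3,4-bis(benzyloxy)phenyl]-2-{[(2E)-3-[3-(benzyloxy)-4-hydroxyphenyl]prop-2-enoyl]oxy}propanoate F7. Its FeCl3 dimerisation gives 12 directly, at the price of 8–5′ benzofuran dimers that must be separated.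

**Further compounds**

F1 | step 6 | tert-butyl (2E)-3-[3-(benzyloxy)-5-bromo-4-hydroxyphenyl]prop-2-enoate | CC(C)(C)OC(=O)/C=C/c1cc(Br)c(O)c(OCc2ccccc2)c1
F2 | step 6 | di-tert-butyl (1R*,2S*)-6-(benzyloxy)-1-[3-(benzyloxy)-5-bromo-4-hydroxyphenyl]-8-bromo-7-hydroxy-1,2-dihydronaphthalene-2,3-dicarboxylate (racemate, one enantiomer drawn) | CC(C)(C)OC(=O)C1=Cc2cc(OCc3ccccc3)c(O)c(Br)c2[C@@H](c2cc(Br)c(O)c(OCc3ccccc3)c2)[C@@H]1C(=O)OC(C)(C)C
F3 | step 6 | (1R,2S)-6-(benzyloxy)-1-[3-(benzyloxy)-5-bromo-4-hydroxyphenyl]-8-bromo-7-hydroxy-1,2-dihydronaphthalene-2,3-dicarboxylic acid (resolved from the racemate) | OC(=O)C1=Cc2cc(OCc3ccccc3)c(O)c(Br)c2[C@@H](c2cc(Br)c(O)c(OCc3ccccc3)c2)[C@@H]1C(=O)O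
F4 | step 6 | benzyl (2S)-3-[3,4-bis(benzyloxy)phenyl]-2-bromopropanoate | Br[C@@H](Cc1ccc(OCc2ccccc2)c(OCc2ccccc2)c1)C(=O)OCc1ccccc1
F5 | step 8 | bis[(2R)-3-[3,4-bis(benzyloxy)phenyl]-1-oxo-1-[(triethylsilyl)oxy]propan-2-yl] (1R,2S)-6-(benzyloxy)-1-[3-(benzyloxy)-4-hydroxyphenyl]-7-hydroxy-1,2-dihydronaphthalene-2,3-dicarboxylate | O=C(O[C@H](Cc1ccc(OCc2ccccc2)c(OCc2ccccc2)c1)C(=O)O[Si](CC)(CC)CC)C1=Cc2cc(OCc3ccccc3)c(O)cc2[C@@H](c2ccc(O)c(OCc3ccccc3)c2)[C@@H]1C(=O)O[C@H](Cc1ccc(OCc2ccccc2)c(OCc2ccccc2)c1)C(=O)O[Si](CC)(CC)CC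
F6 | step 8 | (2R)-2-{[(1R,2S)-6-(benzyloxy)-1-[3-(benzyloxy)-4-hydroxyphenyl]-3-{[(1R)-2-[3,4-bis(benzyloxy)phenyl]-1-carboxyethoxy]carbonyl}-7-hydroxy-1,2-dihydronaphthalene-2-carbonyl]oxy}-3-[3,4-bis(benzyloxy)phenyl]propanoic acid | O=C(O[C@H](Cc1ccc(OCc2ccccc2)c(OCc2ccccc2)c1)C(=O)O)C1=Cc2cc(OCc3ccccc3)c(O)cc2[C@@H](c2ccc(O)c(OCc3ccccc3)c2)[C@@H]1C(=O)O[C@H](Cc1ccc(OCc2ccccc2)c(OCc2ccccc2)c1)C(=O)O
F7 | step 7 | benzyl (2R)-3-[3,4-bis(benzyloxy)phenyl]-2-{[(2E)-3-[3-(benzyloxy)-4-hydroxyphenyl]prop-2-enoyl]oxy}propanoate | O=C(O[C@H](Cc1ccc(OCc2ccccc2)c(OCc2ccccc2)c1)C(=O)OCc1ccccc1)/C=C/c1ccc(O)c(OCc2ccccc2)c1
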